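The meeting on this flask opened with the birch run, whose substrate stood level from the earliest reading: 78.4% at 0.333 h and 78.2% at 2.50 h. The ash run, with 0.41 M of coupling partner against 0.18 M in birch, levelled lower, at 50.8%.

the same everywhere: substrate 0.45 M

| charge | coupling partner | protic impurity | remark | time |
|---|---|---|---|---|
| birch | 0.18 M | 0.45 M | run made earlier |  |
| ash | 0.41 M | 0.45 M | run made earlier |  |
| flask | 0.270 M | 0.450 M |  | 4.0 h |

| run | time / h | product / % | substrate / % |
|---|---|---|---|
| birch | 0.333 | 5.6 | 78.4 |
| birch | 0.500 | 6.0 | 77.9 |
| birch | 0.833 | 7.7 | 78.6 |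
| birch | 1.00 | 7.1 | 78.8 |
| birch | 1.50 | 8.0 | 78.8 |
| birch | 2.50 | 6.6 | 78.2 |
| ash | 0.333 | 10.4 | 50.9 |
| ash | 0.500 | 13.5 | 51.6 |
| ash | 0.833 | 16.1 | 51.0 |
| ash | 1.00 | 16.7 | 50.9 |
| ash | 1.50 | 17.1 | 51.0 |
| ash | 2.50 | 15.4 | 50.8 |

(standard deviation of a reading: 0.5 percentage points)



- the best time, 4.0 h at the latest, for product
- the amount of product, in percent of the substrate charged, at that time

The first speaker pointed out that the highest product reading comes at 1.50 h in both runs and proposed carrying one number: the product per partner, meaning moles of product at that highest reading for each mole of coupling partner charged. The ash run gives 0.188.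

The second speaker set the birch run beside it, at 0.200, but preferred the ash figure: its peak reading of 17.1% is higher than the 8.0% of birch, so the scatter of 0.5 percentage points weighs less on it.

The minute-taker's own reckoning multiplied the ash figure by the partner charge and divided by the substrate charge, which puts the flask at 11.3% near 1.50 h.

The forecast stands close to this but not on it, at 11.5% and 1.3 h, on its own figure of “about 0.19% per 1% partner”.

The flask gives 11.4% at 1.40 h, with 0.0251% of the charged coupling partner, the limiting reagent, left at that time.

    substrate + coupling partner ⇌ intermediate (K = 84.0 L mol⁻¹, k = 0.00830 L mol⁻¹ s⁻¹)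
    intermediate ⇌ product + by-product (K = 1.00 M, k = 3.30 × 10⁻⁴ s⁻¹)
    intermediate → decomposed reagent (k = 5.60 × 10⁻⁴ s⁻¹)
    coupling partner + protic impurity → quenched reagent (k = 0.00600 L mol⁻¹ s⁻¹)

That is 0.190 product per partner in the flask, against the 0.188 read from the ash run. A neighbour flask, the same but charged with 0.68 M of coupling partner, is reckoned by the ash figure at 28.4%. It reaches 25.9%, which is 0.171 product per partner.

The readings were computed from invented constants.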